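**Retrosynthetic overview**

1. Feature: in the target the bond C3–C3'' joins the two pyranone rings (ring C of each flavanone unit; unprimed atoms belong to the 7-hydroxyflavanone unit, double-primed atoms to the 5,7-dihydroxyflavanone unit). C4(=O)–C3–C3''–C4''(=O) is therefore a 1,4-diaryl-1,4-diketone with C3 and C3'' as its α-carbons, and C2 and C2'' are benzylic carbinol-level carbons that each carry a 4-hydroxyphenyl ring.
2. Last disconnections: the five benzyl ethers, then O1–C2 and O1''–C2'' of both pyranone rings (twofold Mitsunobu closure with inversion, after removal of two allyl groups), which leads back to an open-chain syn,syn bis-aldol.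
3. Key disconnection: C2–C3 and C2''–C3'' by a twofold reagent-controlled syn-aldol addition of the bis(Z-boron enolate) of the protected 1,4-diketone to two molecules of 4-(benzyloxy)benzaldehyde (four stereocentres, no ring).
4. Diketone: C3–C3'' by zinc-mediated union of the α-bromo ketone from protected 2',4'-dihydroxyacetophenone with protected 2',4',6'-trihydroxyacetophenone.
5. Ring order: the four benzene rings are bought; the two pyranone rings are the only rings made and close together in the penultimate step.

Key step: step 7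

Assumption: (+)-diisopinocampheylboron triflate, the enantiomer made from (−)-α-pinene, is taken to direct its Z-enolates to the Re face of the aldehyde as it does with simple ethyl ketones; should the opposite sense be found, the (−)-reagent is used and nothing else changes.

**Route**

Step 1
Reactants: 1 2',4'-dihydroxyacetophenone
Product: 2 1-[4-(benzyloxy)-2-hydroxyphenyl]ethanone
Conditions: BnBr (1.05 equiv), K2CO3, acetone, reflux
Reagents that add atoms: benzyl bromide, BrCc1ccccc1
Why: Williamson ether synthesis in which the 2-hydroxyl, held in a hydrogen bond to the ketone, is much the poorer nucleophile, so one equivalent of benzyl bromide should ether only the 4-hydroxyl.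

Step 2
Reactants: 2 1-[4-(benzyloxy)-2-hydroxyphenyl]ethanone
Product: 3 1-[2-(allyloxy)-4-(benzyloxy)phenyl]ethanone
Conditions: allyl bromide, K2CO3, DMF, 60 °C
Reagents that add atoms: allyl bromide, C=CCBr
Why: Williamson ether synthesis under more forcing conditions alkylates the chelated phenol, and the allyl ether is chosen because it can later be removed under nearly neutral conditions beside benzyl ethers and a β-hydroxy ketone.

Step 3
Reactants: 3 1-[2-(allyloxy)-4-(benzyloxy)phenyl]ethanone
Product: 5 1-[2-(allyloxy)-4-(benzyloxy)phenyl]-2-bromoethanone, via trimethylsilyl enol ether 4 (not isolated)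
Conditions: TMSOTf, Et3N, CH2Cl2, 0 °C; then NBS, THF, −78 to 0 °C
Reagents that add atoms: N-bromosuccinimide, O=C1CCC(=O)N1Br
Why: Soft enolisation to the silyl enol ether followed by its electrophilic bromination, in which the enol ether is far more nucleophilic than the allyl alkene or the dialkoxybenzene ring, so bromine should go only to the former methyl carbon.

Step 4
Reactants: 6 2',4',6'-trihydroxyacetophenone
Product: 7 1-[2,4-bis(benzyloxy)-6-hydroxyphenyl]ethanone
Conditions: BnBr (2.05 equiv), K2CO3, DMF, rt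
Reagents that add atoms: benzyl bromide, BrCc1ccccc1
Why: Williamson ether synthesis in which the 4-hydroxyl and one of the two equivalent ortho hydroxyls react, while the ortho hydroxyl left in a hydrogen bond to the ketone should stay free with two equivalents of halide.

Step 5
Reactants: 7 1-[2,4-bis(benzyloxy)-6-hydroxyphenyl]ethanone
Product: 8 1-[2-(allyloxy)-4,6-bis(benzyloxy)phenyl]ethanone
Conditions: allyl bromide, K2CO3, DMF, 60 °C
Reagents that add atoms: allyl bromide, C=CCBr
Why: Williamson ether synthesis of the chelated phenol under the forcing conditions of step 2.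

Step 6
Reactants: 8 1-[2-(allyloxy)-4,6-bis(benzyloxy)phenyl]ethanone (1.5 equiv); 5 1-[2-(allyloxy)-4-(benzyloxy)phenyl]-2-bromoethanone
Product: 9 1-[2-(allyloxy)-4-(benzyloxy)phenyl]-4-[2-(allyloxy)-4,6-bis(benzyloxy)phenyl]butane-1,4-dione
Conditions: ZnCl2, Et2NH, t-BuOH, toluene, rt
Reagents that add atoms: none
Why: Known ZnCl2/Et2NH/t-BuOH-mediated condensation of a methyl ketone with an α-bromomethyl ketone to a 1,4-diketone (formal alkylation of the zinc enolate of 8 by 5), with the less hindered and less electron-rich ketone chosen as the bromide; no stereocentre is formed.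

Step 7
Reactants: 9 1-[2-(allyloxy)-4-(benzyloxy)phenyl]-4-[2-(allyloxy)-4,6-bis(benzyloxy)phenyl]butane-1,4-dione; 10 4-(benzyloxy)benzaldehyde (two molecules add, used in excess)
Product: 14 (2R,3R)-1-[2-(allyloxy)-4-(benzyloxy)phenyl]-4-[2-(allyloxy)-4,6-bis(benzyloxy)phenyl]-2,3-bis{(R)-[4-(benzyloxy)phenyl](hydroxy)methyl}butane-1,4-dione, via bis(enol borinate) 11 (not isolated), via mono-adduct enol borinate 12 (not isolated), via bis(boron aldolate) 13 (not isolated)
Conditions: (+)-Ipc2BOTf (3 equiv), i-Pr2NEt (4 equiv), CH2Cl2, −78 to 0 °C; then 10 (3 equiv), −78 to −20 °C; then H2O2, MeOH, pH 7 buffer, 0 °C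
Reagents that add atoms: none
Why: Proposed new method: twofold soft enolisation of 9 by the boron triflate and the amine should give the (1Z,3Z)-bis(enol borinate) 11, whose enolate carbons C3 and C3'' add in turn to boron-bound aldehyde 10 through closed six-membered chair (Zimmerman–Traxler) transition states, by way of mono-adduct 12 and bis(aldolate) 13, which oxidative work-up frees as diol 14. The closest known reaction type is the isopinocampheyl-controlled syn-aldol addition of Z-boron enolates of ethyl and aryl ketones to aldehydes; new is its use on both ends of the conjugated bis-enolate of a 1,4-diketone. No ring is closed, the bonds made being C2–C3 and C2''–C3''. The Z geometry of each enolate sets the syn relation C2/C3 and C2''/C3'' through the chair, and the isopinocampheyl groups on boron choose the Re face of each aldehyde, which makes C2 and C2'' R and with them C3 and C3'' R (flavanone numbering: 2R,3R,2''R,3''R). The step needs reagent control in the second addition to override the C2 and C3 centres already present, and this should hold because allylic strain puts C3–H in the plane of the remaining enolate and leaves two branches of similar size on its two faces, so the inherent bias of the substrate is small, while a mismatched addition would end in a separable diastereomer and not in the enantiomer. Chemoselectivity rests on the substrate: 10 cannot enolise, 9 has only the two methylene groups to enolise, and the amine-buffered medium at low temperature should leave the allyl and benzyl ethers alone and should not cyclodehydrate the diketone.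

Step 8
Reactants: 14 syn,syn-bis(aldol) diol
Product: 15 (2R,3R)-1-[4-(benzyloxy)-2-hydroxyphenyl]-4-[2,4-bis(benzyloxy)-6-hydroxyphenyl]-2,3-bis{(R)-[4-(benzyloxy)phenyl](hydroxy)methyl}butane-1,4-dione
Conditions: Pd(PPh3)4 (5 mol%), morpholine, THF, rt
Reagents that add atoms: none
Why: Tsuji–Trost-type deallylation in which zerovalent palladium ionises each aryl allyl ether to a π-allyl complex and a phenoxide and morpholine takes up the allyl group, while benzyl ethers, ketones, benzylic alcohols and the four stereocentres should be untouched under these nearly neutral conditions.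

Step 9
Reactants: 15 bis-phenol diol
Product: 16 (2S,3R)-7-(benzyloxy)-2-[4-(benzyloxy)phenyl]-3-{(2S,3R)-5,7-bis(benzyloxy)-2-[4-(benzyloxy)phenyl]-4-oxochroman-3-yl}chroman-4-one
Conditions: PPh3 (3 equiv), DIAD (3 equiv, added last), THF (dilute), 0 °C to rt
Reagents that add atoms: none
Why: Twofold intramolecular Mitsunobu etherification (6-exo-tet closure of each pyranone ring), a known way from 2'-hydroxyaryl β-hydroxy ketones to chroman-4-ones, in which each phenol is the acidic partner and displaces the activated benzylic oxygen with inversion, so that C2 and C2'' change from R to S while C3 and C3'' are not touched and each syn aldol becomes a 2,3-trans ring.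

Step 10
Reactants: 16 penta-O-benzyl biflavanone
Product: 17 (2S,3R)-3-[(2S,3R)-5,7-dihydroxy-2-(4-hydroxyphenyl)-4-oxochroman-3-yl]-7-hydroxy-2-(4-hydroxyphenyl)chroman-4-one
Conditions: H2 (1 atm), Pd/C (10% Pd on carbon), THF–MeOH, rt
Reagents that add atoms: none
Why: Catalytic hydrogenolysis of the five benzyl ethers under neutral conditions at one atmosphere, under which the ketones and the ring C2–O bonds of flavanones normally survive and no stereocentre is touched.

**Compound list**

1 | 2',4'-dihydroxyacetophenone | CC(=O)c1ccc(O)cc1O | starting material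
2 | 1-[4-(benzyloxy)-2-hydroxyphenyl]ethanone | CC(=O)c1ccc(OCc2ccccc2)cc1O | intermediate
3 | 1-[2-(allyloxy)-4-(benzyloxy)phenyl]ethanone | CC(=O)c1ccc(OCc2ccccc2)cc1OCC=C | intermediate
4 | {1-[2-(allyloxy)-4-(benzyloxy)phenyl]vinyloxy}trimethylsilane (silyl enol ether, not isolated) | C=C(O[Si](C)(C)C)c1ccc(OCc2ccccc2)cc1OCC=C | intermediate
5 | 1-[2-(allyloxy)-4-(benzyloxy)phenyl]-2-bromoethanone | O=C(CBr)c1ccc(OCc2ccccc2)cc1OCC=C | intermediate
6 | 2',4',6'-trihydroxyacetophenone | CC(=O)c1c(O)cc(O)cc1O | starting material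
7 | 1-[2,4-bis(benzyloxy)-6-hydroxyphenyl]ethanone | CC(=O)c1c(O)cc(OCc2ccccc2)cc1OCc1ccccc1 | intermediate
8 | 1-[2-(allyloxy)-4,6-bis(benzyloxy)phenyl]ethanone | CC(=O)c1c(OCC=C)cc(OCc2ccccc2)cc1OCc1ccccc1 | intermediate
9 | 1-[2-(allyloxy)-4-(benzyloxy)phenyl]-4-[2-(allyloxy)-4,6-bis(benzyloxy)phenyl]butane-1,4-dione | O=C(CCC(=O)c1c(OCC=C)cc(OCc2ccccc2)cc1OCc1ccccc1)c1ccc(OCc2ccccc2)cc1OCC=C | intermediate
10 | 4-(benzyloxy)benzaldehyde | O=Cc1ccc(OCc2ccccc2)cc1 | starting material
11 | (1Z,3Z)-1-[2-(allyloxy)-4-(benzyloxy)phenyl]-4-[2-(allyloxy)-4,6-bis(benzyloxy)phenyl]-1,4-bis(diisopinocampheylboryloxy)buta-1,3-diene (bis(enol borinate), not isolated; isopinocampheyl groups from (−)-α-pinene) | B([C@H]1C[C@H]2C[C@@H]([C@@H]1C)C2(C)C)([C@H]1C[C@H]2C[C@@H]([C@@H]1C)C2(C)C)O/C(c1ccc(OCc2ccccc2)cc1OCC=C)=C\C=C(/OB([C@H]1C[C@H]2C[C@@H]([C@@H]1C)C2(C)C)[C@H]1C[C@H]2C[C@@H]([C@@H]1C)C2(C)C)c1c(OCC=C)cc(OCc2ccccc2)cc1OCc1ccccc1 | intermediate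
12 | mono-adduct: (2R,3R) O-diisopinocampheylboryl aldolate at C2–C3 that still carries the Z-enol borinate of the other ketone (not isolated; drawn for first addition at C3, the other order converges on 13) | O=C(c1ccc(OCc2ccccc2)cc1OCC=C)[C@@H]([C@@H](OB([C@H]1C[C@H]2C[C@@H]([C@@H]1C)C2(C)C)[C@H]1C[C@H]2C[C@@H]([C@@H]1C)C2(C)C)c1ccc(OCc2ccccc2)cc1)/C=C(\OB([C@H]1C[C@H]2C[C@@H]([C@@H]1C)C2(C)C)[C@H]1C[C@H]2C[C@@H]([C@@H]1C)C2(C)C)c1c(OCC=C)cc(OCc2ccccc2)cc1OCc1ccccc1 | intermediate
13 | bis(O-diisopinocampheylboryl) ether of 14 (bis(boron aldolate), not isolated) | O=C(c1ccc(OCc2ccccc2)cc1OCC=C)[C@@H]([C@@H](OB([C@H]1C[C@H]2C[C@@H]([C@@H]1C)C2(C)C)[C@H]1C[C@H]2C[C@@H]([C@@H]1C)C2(C)C)c1ccc(OCc2ccccc2)cc1)[C@H]([C@@H](OB([C@H]1C[C@H]2C[C@@H]([C@@H]1C)C2(C)C)[C@H]1C[C@H]2C[C@@H]([C@@H]1C)C2(C)C)c1ccc(OCc2ccccc2)cc1)C(=O)c1c(OCC=C)cc(OCc2ccccc2)cc1OCc1ccccc1 | intermediate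
14 | (2R,3R)-1-[2-(allyloxy)-4-(benzyloxy)phenyl]-4-[2-(allyloxy)-4,6-bis(benzyloxy)phenyl]-2,3-bis{(R)-[4-(benzyloxy)phenyl](hydroxy)methyl}butane-1,4-dione (syn,syn bis-aldol; 2R,3R,2''R,3''R in flavanone numbering) | O=C(c1ccc(OCc2ccccc2)cc1OCC=C)[C@@H]([C@@H](O)c1ccc(OCc2ccccc2)cc1)[C@H]([C@@H](O)c1ccc(OCc2ccccc2)cc1)C(=O)c1c(OCC=C)cc(OCc2ccccc2)cc1OCc1ccccc1 | intermediate
15 | (2R,3R)-1-[4-(benzyloxy)-2-hydroxyphenyl]-4-[2,4-bis(benzyloxy)-6-hydroxyphenyl]-2,3-bis{(R)-[4-(benzyloxy)phenyl](hydroxy)methyl}butane-1,4-dione | O=C(c1ccc(OCc2ccccc2)cc1O)[C@@H]([C@@H](O)c1ccc(OCc2ccccc2)cc1)[C@H]([C@@H](O)c1ccc(OCc2ccccc2)cc1)C(=O)c1c(O)cc(OCc2ccccc2)cc1OCc1ccccc1 | intermediate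
16 | (2S,3R)-7-(benzyloxy)-2-[4-(benzyloxy)phenyl]-3-{(2S,3R)-5,7-bis(benzyloxy)-2-[4-(benzyloxy)phenyl]-4-oxochroman-3-yl}chroman-4-one (both rings 2,3-trans) | O=C1c2ccc(OCc3ccccc3)cc2O[C@H](c2ccc(OCc3ccccc3)cc2)[C@H]1[C@H]1C(=O)c2c(OCc3ccccc3)cc(OCc3ccccc3)cc2O[C@@H]1c1ccc(OCc2ccccc2)cc1 | intermediate
17 | (2S,3R)-3-[(2S,3R)-5,7-dihydroxy-2-(4-hydroxyphenyl)-4-oxochroman-3-yl]-7-hydroxy-2-(4-hydroxyphenyl)chroman-4-one (2S,3R,2''S,3''R) | O=C1c2ccc(O)cc2O[C@H](c2ccc(O)cc2)[C@H]1[C@H]1C(=O)c2c(O)cc(O)cc2O[C@@H]1c1ccc(O)cc1 | target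

**Count and risks**

Total step count: 10. Longest linear sequence: 8 steps (steps 1, 2, 3, 6, 7, 8, 9, 10).

Steps most likely to fail:

Step 7 (bears the label). The second addition has to form a bond next to the crowded C3–C3'' axis and may stall at the mono-adduct, the first-formed stereocentres may erode reagent control in the second addition, and the Lewis acid may cyclodehydrate the diketone before both enolates have formed. The fallback sets out from 9 and returns at 14 and uses one ordinary Ipc-controlled syn-aldol at a time. Compound 9 is treated with about one equivalent of (+)-Ipc2BOTf/i-Pr2NEt and one equivalent of 10, which should give the mono-aldol as either or both of the regioisomers (R)-2-{(R)-[4-(benzyloxy)phenyl](hydroxy)methyl}-1-[2-(allyloxy)-4-(benzyloxy)phenyl]-4-[2-(allyloxy)-4,6-bis(benzyloxy)phenyl]butane-1,4-dione F1 and (R)-3-{(R)-[4-(benzyloxy)phenyl](hydroxy)methyl}-1-[2-(allyloxy)-4-(benzyloxy)phenyl]-4-[2-(allyloxy)-4,6-bis(benzyloxy)phenyl]butane-1,4-dione F2; recovered 9 is recycled. F1 and F2, together or apart, are then submitted to a second aldol of the same kind with a further 2.2 equivalents of the boron triflate (the first equivalent turns the free hydroxyl into its borinate) and 10, and both converge on 14 after oxidative work-up.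

Step 9. The activated β-hydroxyl may be lost by elimination toward the α-substituted enone. Because the bis-aldol is also a 1,4-diol, ether formation between the two carbinols may compete with phenoxide closure. The 4-benzyloxybenzylic oxyphosphonium may also ionise, so that inversion is incomplete. The fallback sets out from 15 and returns at 16 and gives up inversion for substrate control. Compound 15 is treated with a catalytic Brønsted acid (camphorsulfonic acid, CH2Cl2, molecular sieves, 0 °C to rt). Each 4-benzyloxybenzylic alcohol should ionise to a para-quinone-methide-like cation that the neighbouring phenol captures in a six-membered closure. C2 and C2'' are then set by C3 and C3'', the aryl group settling trans to the C3 substituent, and since closure at C2 is reversible under these conditions the trans,trans compound 16 is the expected thermodynamic product. This fallback makes no compound outside the list (F0).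

Step 6. Attack of the zinc enolate on the electron-rich bromo ketone may be slow, so that amination of the bromide by diethylamine or self-condensation takes over. The fallback sets out from 8 and 5 and returns at 9 by the acetoacetic-ester logic. Ketone 8 is C-acylated (NaH, dimethyl carbonate, THF, reflux) to methyl 3-[2-(allyloxy)-4,6-bis(benzyloxy)phenyl]-3-oxopropanoate F3. Its stabilised enolate is alkylated with 5 (K2CO3, acetone, rt) to methyl 2-[2-(allyloxy)-4,6-bis(benzyloxy)benzoyl]-4-[2-(allyloxy)-4-(benzyloxy)phenyl]-4-oxobutanoate F4 (racemic). Krapcho dealkoxycarbonylation (LiCl, wet DMSO, 130 °C) then gives 9.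

**Further compounds**

F1 | step 7 | (R)-2-{(R)-[4-(benzyloxy)phenyl](hydroxy)methyl}-1-[2-(allyloxy)-4-(benzyloxy)phenyl]-4-[2-(allyloxy)-4,6-bis(benzyloxy)phenyl]butane-1,4-dione | O=C(c1ccc(OCc2ccccc2)cc1OCC=C)[C@@H]([C@@H](O)c1ccc(OCc2ccccc2)cc1)CC(=O)c1c(OCC=C)cc(OCc2ccccc2)cc1OCc1ccccc1
F2 | step 7 | (R)-3-{(R)-[4-(benzyloxy)phenyl](hydroxy)methyl}-1-[2-(allyloxy)-4-(benzyloxy)phenyl]-4-[2-(allyloxy)-4,6-bis(benzyloxy)phenyl]butane-1,4-dione | O=C(c1ccc(OCc2ccccc2)cc1OCC=C)C[C@H]([C@@H](O)c1ccc(OCc2ccccc2)cc1)C(=O)c1c(OCC=C)cc(OCc2ccccc2)cc1OCc1ccccc1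
F0 | step 9 | none | none
F3 | step 6 | methyl 3-[2-(allyloxy)-4,6-bis(benzyloxy)phenyl]-3-oxopropanoate | COC(=O)CC(=O)c1c(OCC=C)cc(OCc2ccccc2)cc1OCc1ccccc1
F4 | step 6 | methyl 2-[2-(allyloxy)-4,6-bis(benzyloxy)benzoyl]-4-[2-(allyloxy)-4-(benzyloxy)phenyl]-4-oxobutanoate (racemic) | COC(=O)C(CC(=O)c1ccc(OCc2ccccc2)cc1OCC=C)C(=O)c1c(OCC=C)cc(OCc2ccccc2)cc1OCc1ccccc1
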